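**Retrosynthetic overview**

1. Ring A (C1–C6; spiro[5.5]undecane numbering, ring B = C6–C11) is made last by cutting C1–C2 and C3–C4: C2–C3 come from (Z)-BrCH=CHOSiMe3, and C1 and C5 are the two identical isopropenyl groups of (1R,2R)-2-bromo-1-chloro-1-methyl-4,4-di(prop-1-en-2-yl)cyclohexane.
2. Enabling feature: Br on C8 (ring B) is 1,3-cis to C1 across C7 and spiro C6, so Br, C8, C7, C6 and C1 can close a five-membered bromonium ring; this ring chooses one of the two arms (sets C6), tames the tertiary cation at C1 and passes ring-B chirality on to C2 and C3.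
3. The diisopropenyl compound comes from the 1,1-diacetyl compound and the 1,1-bis(acid chloride); the latter comes from a bridged bromolactone by ring-opening chlorination (C–O to C–Cl with retention through a three-membered bromonium ion).
4. The bromolactone comes from enantioselective bromolactonization of achiral 4-methylcyclohex-3-ene-1,1-dicarboxylic acid, made from dimethyl malonate, formaldehyde and isoprene.
5. Ring order: ring B by Diels–Alder (step 1), temporary lactone ring (step 3, opened in step 4), ring A last (step 8).

Key step: step 8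

Assumption: the cinchona catalyst is used as the pseudoenantiomer that delivers Br+ to the alkene face that leads to the (1R,4S,6R)-lactone 7.

**Step 1**
Reactants: 1 dimethyl malonate; 2 formaldehyde (as paraformaldehyde); 3 isoprene (2-methylbuta-1,3-diene)
Product: 5 dimethyl 4-methylcyclohex-3-ene-1,1-dicarboxylate, via dimethyl methylidenemalonate 4 (not isolated)
Conditions: (CH2O)n, Cu(OAc)2 (5 mol %), KOAc (5 mol %), AcOH, isoprene (3 equiv), 95 °C, sealed vessel
Reagents that add atoms: none
Why: Knoevenagel condensation gives the doubly activated alkene 4, which isoprene traps in a Diels–Alder reaction with the usual para orientation (methyl 1,4 to the quaternary carbon), and no stereocentre is formed.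

**Step 2**
Reactants: 5 dimethyl 4-methylcyclohex-3-ene-1,1-dicarboxylate
Product: 6 4-methylcyclohex-3-ene-1,1-dicarboxylic acid
Conditions: KOH (4 equiv), MeOH–H2O, 65 °C; then 2 M HCl, 0 °C; crystallisation
Reagents that add atoms: potassium hydroxide, [K+].[OH-]
Why: Saponification of the geminal diester followed by cold acidification should give the crystalline malonic acid without decarboxylation and lets the minor 3-methyl regioisomer from step 1 be removed; no stereocentre is present.

**Step 3**
Reactants: 6 4-methylcyclohex-3-ene-1,1-dicarboxylic acid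
Product: 7 (1R,4S,6R)-6-bromo-1-methyl-3-oxo-2-oxabicyclo[2.2.2]octane-4-carboxylic acid
Conditions: NBS (1.05 equiv), (DHQ)2PHAL or (DHQD)2PHAL (10 mol %; pseudoenantiomer chosen for (1R,4S,6R)-7), CHCl3–toluene 1:1, −40 °C; recrystallisation
Reagents that add atoms: N-bromosuccinimide, O=C1CCC(=O)N1Br
Why: Catalytic enantioselective bromolactonization: the cinchona catalyst selects the enantiotopic alkene face for Br+, and the carboxyl group on the opposite face opens the bromonium ion anti at the tertiary carbon (Markovnikov), so that the C–Br centre, the C–O centre and the bridgehead are set together and the temporary bicyclo[2.2.2] lactone ring is formed.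

**Step 4**
Reactants: 7 (1R,4S,6R)-6-bromo-1-methyl-3-oxo-2-oxabicyclo[2.2.2]octane-4-carboxylic acid
Product: 8 (3R,4R)-3-bromo-4-chloro-4-methylcyclohexane-1,1-dicarbonyl dichloride
Conditions: SOCl2 (6 equiv), ZnCl2 (10 mol %), toluene, 60 °C; evaporation
Reagents that add atoms: thionyl chloride, ClS(Cl)=O
Why: Ring-opening chlorination of a lactone with SOCl2/ZnCl2: the tertiary C–O bond ionises with help of the antiperiplanar bromine and chloride opens the three-membered bromonium ion at the tertiary carbon, so that Cl takes the place of O with retention (Br and Cl trans), while both carboxyl carbons become identical acid chlorides and the quaternary carbon is no longer stereogenic.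

**Step 5**
Reactants: 8 (3R,4R)-3-bromo-4-chloro-4-methylcyclohexane-1,1-dicarbonyl dichloride
Product: 9 1,1'-[(3R,4R)-3-bromo-4-chloro-4-methylcyclohexane-1,1-diyl]di(ethan-1-one)
Conditions: Me2CuLi (2.5 equiv, from CuI and MeLi), Et2O, −78 °C; aq. NH4Cl
Reagents that add atoms: lithium dimethylcuprate, [Li+].C[Cu-]C
Why: Ketone synthesis from an acid chloride and a lithium dialkylcuprate, which stops at the ketone and should leave the secondary bromide and the tertiary chloride untouched at −78 °C; the two halogen-bearing stereocentres are not involved.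

**Step 6**
Reactants: 9 1,1'-[(3R,4R)-3-bromo-4-chloro-4-methylcyclohexane-1,1-diyl]di(ethan-1-one)
Product: 10 (1R,2R)-2-bromo-1-chloro-1-methyl-4,4-di(prop-1-en-2-yl)cyclohexane
Conditions: Cp2Ti(μ-Cl)(μ-CH2)AlMe2 (Tebbe reagent, 2.6 equiv), pyridine (cat.), THF–toluene, −40 → 0 °C
Reagents that add atoms: Tebbe reagent Cp2Ti(μ-Cl)(μ-CH2)AlMe2, C[Al](C)C[Ti](Cl)(C1C=CC=C1)C1C=CC=C1
Why: Tebbe olefination (titanium methylidene, [2+2] then retro-[2+2]) methylenates both hindered ketones under non-basic conditions, so that neither retro-Claisen cleavage of the 1,3-diketone nor elimination of HCl or HBr should compete; the stereocentres are unchanged.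

**Step 7**
Reactants: 11 (ethenyloxy)trimethylsilane
Product: 13 (Z)-[(2-bromoethenyl)oxy]trimethylsilane, via bromoacetaldehyde 12 (not isolated)
Conditions: Br2 (1.0 equiv), CH2Cl2, −78 °C; then i-Pr2NEt (1.2 equiv), −78 → 20 °C; filtration, distillation
Reagents that add atoms: bromine, BrBr
Why: Bromination of a silyl enol ether gives α-bromo aldehyde 12 and Me3SiBr, which together with the hindered amine silylate 12 on oxygen (soft enolisation) to the Z enol ether, the isomer favoured for 2-halo enol ethers.

**Step 8**
Reactants: 10 (1R,2R)-2-bromo-1-chloro-1-methyl-4,4-di(prop-1-en-2-yl)cyclohexane; 13 (Z)-[(2-bromoethenyl)oxy]trimethylsilane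
Product: 16 (2R,3S,6R,8R,9R)-2,8-dibromo-9-chloro-1,1,9-trimethyl-5-methylidenespiro[5.5]undecan-3-ol, via bridged bromonium triflimide 14 (not isolated), via α-bromo aldehyde 15 (not isolated)
Conditions: HNTf2 (1.0 equiv), CH2Cl2, −78 °C, 15 min; then 13 (1.05 equiv, slow addition), −78 → −45 °C; Et3N quench; 1 M aq. citric acid–THF work-up
Reagents that add atoms: none
Why: Proposed new method: HNTf2 protonates an isopropenyl group of 10 (Markovnikov; the proton can move between the two arms), and the tertiary cation on the arm that is 1,3-cis to the ring bromine is captured by that bromine as the five-membered bridged bromonium ion 14 (Br, C8, C7, C6, C1), which should persist with the non-nucleophilic NTf2 anion, resist Wagner–Meerwein and alkenyl shifts and lock ring B; the enol ether 13 then attacks C1 anti to Br+ (C1–C2 bond), and the O-silylated α-bromo aldehyde 15, activated by the Me3SiNTf2 formed in situ, closes ring A by an intramolecular carbonyl-ene reaction with the second isopropenyl group (C3–C4 bond), the allylic methyl hydrogen passing to oxygen so that the C5 methylidene and the C3 hydroxyl appear directly. The closest known reaction types are the Lewis-acid SN1 α-tert-alkylation of silyl enol ethers by tertiary carbocations, the opening of five-membered cyclic halonium ions (1,4-halogen participation) at the more substituted carbon, and the Lewis-acid type 2 carbonyl-ene cyclisation of 6-methylhept-6-enals to 3-methylidenecyclohexanols; new are the bromine-bridged cation as alkylating agent and the coupling of the two events. Ring A is closed by the ene step through a six-membered chair in which the ene double bond lies inside the new ring and the carbonyl group outside it (tether on the central ene carbon). C6 is set by the bridge, since only the arm cis to Br on C8 can be bridged; C2 is set in the attack on the rigid bicyclic ion, the nucleophile entering between the remaining isopropenyl group and C11 with its hydrogen turned to the isopropenyl group and its oxygen-bearing carbon turned away from quaternary C6 (2R, the least secure element); C3 is set in the ene chair with the C2–Br bond equatorial and anti to the forming C3–C4 bond and the C=O group axial towards the methyl hydrogen, which should give the cis bromohydrin (3S). The step needs a choice between two identical arms (secured by the 1,3-cis bromine), attack at the tertiary and not the secondary bromonium carbon (secured by the cationic character of C1), consumption of 13 by 14 before it meets aldehyde 15 (secured by slow addition of one equivalent), and survival of the methylidene group and the tertiary chloride (secured by −78 °C and the amine quench).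

**Compound list**

1 | dimethyl malonate | COC(=O)CC(=O)OC | starting material
2 | formaldehyde (as paraformaldehyde) | C=O | starting material
3 | isoprene (2-methylbuta-1,3-diene) | C=CC(C)=C | starting material
4 | dimethyl methylidenemalonate | C=C(C(=O)OC)C(=O)OC | intermediate
5 | dimethyl 4-methylcyclohex-3-ene-1,1-dicarboxylate | COC(=O)C1(C(=O)OC)CCC(C)=CC1 | intermediate
6 | 4-methylcyclohex-3-ene-1,1-dicarboxylic acid | OC(=O)C1(C(=O)O)CCC(C)=CC1 | intermediate
7 | (1R,4S,6R)-6-bromo-1-methyl-3-oxo-2-oxabicyclo[2.2.2]octane-4-carboxylic acid | OC(=O)[C@@]12CC[C@@](C)(OC1=O)[C@H](Br)C2 | intermediate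
8 | (3R,4R)-3-bromo-4-chloro-4-methylcyclohexane-1,1-dicarbonyl dichloride | ClC(=O)C1(C(Cl)=O)CC[C@@](C)(Cl)[C@H](Br)C1 | intermediate
9 | 1,1'-[(3R,4R)-3-bromo-4-chloro-4-methylcyclohexane-1,1-diyl]di(ethan-1-one) | CC(=O)C1(C(C)=O)CC[C@@](C)(Cl)[C@H](Br)C1 | intermediate
10 | (1R,2R)-2-bromo-1-chloro-1-methyl-4,4-di(prop-1-en-2-yl)cyclohexane | C=C(C)C1(C(C)=C)CC[C@@](C)(Cl)[C@H](Br)C1 | intermediate
11 | (ethenyloxy)trimethylsilane | C=CO[Si](C)(C)C | starting material
12 | bromoacetaldehyde | O=CCBr | intermediate
13 | (Z)-[(2-bromoethenyl)oxy]trimethylsilane | Br/C=C\O[Si](C)(C)C | intermediate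
14 | (1R,4R,5R)-4-chloro-4,7,7-trimethyl-1-(prop-1-en-2-yl)-6-bromoniabicyclo[3.2.1]octane bis(trifluoromethanesulfonyl)azanide (Br+ bridges C8 and C1 of the target) | CC1(C)[Br+][C@@H]2C[C@@]1(C(C)=C)CC[C@@]2(C)Cl.FC(F)(F)S(=O)(=O)[N-]S(=O)(=O)C(F)(F)F | intermediate
15 | (2R)-2-bromo-3-[(1R,3R,4R)-3-bromo-4-chloro-4-methyl-1-(prop-1-en-2-yl)cyclohexyl]-3-methylbutanal | O=C[C@H](Br)C(C)(C)[C@]1(C(C)=C)CC[C@@](C)(Cl)[C@H](Br)C1 | intermediate
16 | (2R,3S,6R,8R,9R)-2,8-dibromo-9-chloro-1,1,9-trimethyl-5-methylidenespiro[5.5]undecan-3-ol | C=C1C[C@H](O)[C@H](Br)C(C)(C)[C@@]12CC[C@@](C)(Cl)[C@H](Br)C2 | target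

**Step count**

Total step count: 8. Longest linear sequence: 7 steps (steps 1–6 and 8; step 7 makes the two-carbon partner).

**Three steps most likely to fail**

Step 8 (Proposed new method). The cation may ionise and react without bromine bridging, which would open the way to 1,2-alkenyl shift or oligomerisation and to loss of facial control at C2 and of arm selection at C6; acid may also move the exocyclic double bond into the ring. The fallback uses known reaction types, fixes C6 by the lactone tether and C2 by reagent control, and sets out from 7.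
- The free acid of 7 is methylated (Me3SiCHN2, MeOH) to methyl (1R,4S,6R)-6-bromo-1-methyl-3-oxo-2-oxabicyclo[2.2.2]octane-4-carboxylate F1.
- SOCl2/ZnCl2 opens the lactone to methyl (1S,3R,4R)-3-bromo-4-chloro-1-(chlorocarbonyl)-4-methylcyclohexane-1-carboxylate F2.
- Me2CuLi at −78 °C gives methyl (1R,3R,4R)-1-acetyl-3-bromo-4-chloro-4-methylcyclohexane-1-carboxylate F3.
- Tebbe olefination gives methyl (1R,3R,4R)-3-bromo-4-chloro-4-methyl-1-(prop-1-en-2-yl)cyclohexane-1-carboxylate F4, whose isopropenyl arm is trans to Br and becomes C5.
- MeLi/CeCl3 turns the ester cis to Br into 2-[(1R,3R,4R)-3-bromo-4-chloro-4-methyl-1-(prop-1-en-2-yl)cyclohexyl]propan-2-ol F5.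
- (CF3CO)2O/pyridine gives 2-[(1R,3R,4R)-3-bromo-4-chloro-4-methyl-1-(prop-1-en-2-yl)cyclohexyl]propan-2-yl trifluoroacetate F6.
- SN1 alkylation of the bromine-free enol ether 11 with F6 (TiCl4, CH2Cl2, −78 °C) gives 3-[(1R,3R,4R)-3-bromo-4-chloro-4-methyl-1-(prop-1-en-2-yl)cyclohexyl]-3-methylbutanal F7.
- Enantioselective α-bromination of F7 (α,α-bis[3,5-bis(trifluoromethyl)phenyl]prolinol trimethylsilyl ether as catalyst, enantiomer chosen for 2R; 4,4-dibromo-2,6-di-tert-butylcyclohexa-2,5-dien-1-one as bromine source) gives 15, where the fallback comes back to the route.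
- 15 is then closed to 16 with Me2AlCl (CH2Cl2, −78 °C, type 2 carbonyl-ene).

Step 3. The catalyst may discriminate the two alkene faces insufficiently, or carboxylate attack at the secondary carbon may compete and give the [3.2.1] lactone. The fallback replaces catalysis by classical resolution and sets out from 6. Bromolactonization with NBS/NaHCO3 in MeCN should give the racemate, that is 7 together with its (1S,4R,6S)-enantiomer F8. Crystallisation with 1-phenylethanamine, its enantiomer chosen to precipitate 7, should give the less soluble 1-phenylethanaminium salt of 7, F9. Acidification (1 M HCl) releases 7, where the fallback comes back to the route.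

Step 4. At 60 °C the tertiary chloride may lose HCl or HBr by E1 elimination, or chloride may be captured without the bromonium ion and scramble the Br/Cl relationship. The fallback separates the two events and sets out from 7. TiCl4 in CH2Cl2 (−78 → 0 °C) should ionise the lactone C–O bond at low temperature and return chloride through the bromonium ion to give (3R,4R)-3-bromo-4-chloro-4-methylcyclohexane-1,1-dicarboxylic acid F10. (COCl)2 with catalytic DMF at 20 °C then gives 8, where the fallback comes back to the route.

**Further compounds**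

F1 | step 8 | methyl (1R,4S,6R)-6-bromo-1-methyl-3-oxo-2-oxabicyclo[2.2.2]octane-4-carboxylate | COC(=O)[C@@]12CC[C@@](C)(OC1=O)[C@H](Br)C2
F2 | step 8 | methyl (1S,3R,4R)-3-bromo-4-chloro-1-(chlorocarbonyl)-4-methylcyclohexane-1-carboxylate | ClC(=O)[C@@]1(C(=O)OC)CC[C@@](C)(Cl)[C@H](Br)C1
F3 | step 8 | methyl (1R,3R,4R)-1-acetyl-3-bromo-4-chloro-4-methylcyclohexane-1-carboxylate | CC(=O)[C@@]1(C(=O)OC)CC[C@@](C)(Cl)[C@H](Br)C1
F4 | step 8 | methyl (1R,3R,4R)-3-bromo-4-chloro-4-methyl-1-(prop-1-en-2-yl)cyclohexane-1-carboxylate | C=C(C)[C@@]1(C(=O)OC)CC[C@@](C)(Cl)[C@H](Br)C1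
F5 | step 8 | 2-[(1R,3R,4R)-3-bromo-4-chloro-4-methyl-1-(prop-1-en-2-yl)cyclohexyl]propan-2-ol | C=C(C)[C@@]1(C(C)(C)O)CC[C@@](C)(Cl)[C@H](Br)C1
F6 | step 8 | 2-[(1R,3R,4R)-3-bromo-4-chloro-4-methyl-1-(prop-1-en-2-yl)cyclohexyl]propan-2-yl trifluoroacetate | C=C(C)[C@@]1(C(C)(C)OC(=O)C(F)(F)F)CC[C@@](C)(Cl)[C@H](Br)C1
F7 | step 8 | 3-[(1R,3R,4R)-3-bromo-4-chloro-4-methyl-1-(prop-1-en-2-yl)cyclohexyl]-3-methylbutanal | O=CCC(C)(C)[C@]1(C(C)=C)CC[C@@](C)(Cl)[C@H](Br)C1
F8 | step 3 | (1S,4R,6S)-6-bromo-1-methyl-3-oxo-2-oxabicyclo[2.2.2]octane-4-carboxylic acid | OC(=O)[C@]12CC[C@](C)(OC1=O)[C@@H](Br)C2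
F9 | step 3 | 1-phenylethanaminium (1R,4S,6R)-6-bromo-1-methyl-3-oxo-2-oxabicyclo[2.2.2]octane-4-carboxylate (configuration of the amine not encoded in the SMILES) | CC([NH3+])c1ccccc1.[O-]C(=O)[C@@]12CC[C@@](C)(OC1=O)[C@H](Br)C2
F10 | step 4 | (3R,4R)-3-bromo-4-chloro-4-methylcyclohexane-1,1-dicarboxylic acid | OC(=O)C1(C(=O)O)CC[C@@](C)(Cl)[C@H](Br)C1
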